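**Retrosynthetic overview**
1. Target 15 comes from 14, its bis-TIPS ether, by fluoride desilylation.
2. 14 comes from 6 and 10 by cutting C4–C4a and O1–C2: ring C is made last and in one operation, rings A and B are bought as arenes. The C2–C3–C4 unit arrives as aryl vinyl ketone 10 (C4 = CH2 terminus, C2 = carbonyl carbon, one oxidation level above the target), and C2–H is set by asymmetric hydride transfer in the same flask.
3. Enabling feature: in ring A, C4a is ortho/para to O1, O5 and O7 and its neighbour C8a carries O1, so ring A is a C,O-1,3-dinucleophile. C8 (prenyl) lies between O1 and O7, so ring-A piece 6 has a twofold axis through C8 and C5 that makes C4a/C6 and O1/O7 pairwise identical; with O5 silylated, only the hydroxyl next to the prenylated carbon can close. C2, benzylic and bound to O1, is a planar oxocarbenium carbon at the ketone level.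
4. 6 comes from phloroglucinol 1 (mono-silylation, bis-MOM ether, directed lithiation/prenylation between the MOM ethers, acetal cleavage); 10 comes from 3-hydroxy-5-methoxybenzaldehyde 7 (silylation, vinyl Grignard addition, oxidation).

Key step: step 8

Remark: the target is the (2S)-flavan; which enantiomer of the phosphoric acid gives the (S) sense in step 8 has to be found by experiment, (R)-TRIP is written and its mirror image would be used otherwise; 1 and 7 are taken as commercial.

**Step 1**
Reactants: 1 phloroglucinol (anhydrous, 2 equiv)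
Product: 2 5-[(triisopropylsilyl)oxy]benzene-1,3-diol
Conditions: TIPSCl (1 equiv), imidazole, DMF, 0 °C to rt
Reagents that add atoms: triisopropylsilyl chloride, CC(C)[Si](Cl)(C(C)C)C(C)C
Why: Imidazole-promoted phenol silylation of a triol whose three hydroxyls are equivalent, so the mono-ether is a single compound and excess 1 should hold back double silylation.

**Step 2**
Reactants: 2 5-[(triisopropylsilyl)oxy]benzene-1,3-diol
Product: 3 [3,5-bis(methoxymethoxy)phenoxy]triisopropylsilane
Conditions: MOMCl (2.5 equiv), i-Pr2NEt, CH2Cl2, 0 °C to rt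
Reagents that add atoms: chloromethyl methyl ether, COCCl
Why: O-alkylation of both phenols (MOM protection) under amine base should leave the hindered aryl TIPS ether untouched and installs the two directing groups for step 3.

**Step 3**
Reactants: 3 [3,5-bis(methoxymethoxy)phenoxy]triisopropylsilane
Product: 5 [3,5-bis(methoxymethoxy)-4-(3-methylbut-2-en-1-yl)phenoxy]triisopropylsilane, via aryllithium 4 (not isolated)
Conditions: n-BuLi, TMEDA, THF, 0 °C; then CuI (10 mol %), prenyl bromide, −78 °C to rt
Reagents that add atoms: prenyl bromide (1-bromo-3-methylbut-2-ene), CC(C)=CCBr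
Why: Directed ortho-metalation should occur at the carbon flanked by two MOM ethers (cooperative coordination, the bulky TIPS ether is a poor director), and the copper-assisted SN2 alkylation of the aryllithium places the prenyl group on the symmetry axis.

**Step 4**
Reactants: 5 [3,5-bis(methoxymethoxy)-4-(3-methylbut-2-en-1-yl)phenoxy]triisopropylsilane
Product: 6 2-(3-methylbut-2-en-1-yl)-5-[(triisopropylsilyl)oxy]benzene-1,3-diol
Conditions: HCl (0.5 M), MeOH, rt to 40 °C, stopped at full conversion
Reagents that add atoms: none
Why: Acid-catalysed acetal exchange with methanol cleaves both MOM ethers under conditions mild enough that the aryl TIPS ether and, with careful monitoring, the prenyl alkene should survive.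

**Step 5**
Reactants: 7 3-hydroxy-5-methoxybenzaldehyde
Product: 8 3-methoxy-5-[(triisopropylsilyl)oxy]benzaldehyde
Conditions: TIPSCl, imidazole, DMF, rt
Reagents that add atoms: triisopropylsilyl chloride, CC(C)[Si](Cl)(C(C)C)C(C)C
Why: Standard phenol silylation; the TIPS ether removes the acidic proton for step 6 and lowers the nucleophilicity of ring B for step 8.

**Step 6**
Reactants: 8 3-methoxy-5-[(triisopropylsilyl)oxy]benzaldehyde
Product: 9 rac-1-{3-methoxy-5-[(triisopropylsilyl)oxy]phenyl}prop-2-en-1-ol
Conditions: CH2=CHMgBr, THF, −78 to 0 °C; then H2O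
Reagents that add atoms: vinylmagnesium bromide, C=C[Mg]Br
Why: Grignard 1,2-addition to the aldehyde gives the allylic alcohol as a racemate, which does not matter because this stereocenter is removed in step 7.

**Step 7**
Reactants: 9 rac-1-{3-methoxy-5-[(triisopropylsilyl)oxy]phenyl}prop-2-en-1-ol
Product: 10 1-{3-methoxy-5-[(triisopropylsilyl)oxy]phenyl}prop-2-en-1-one
Conditions: Dess–Martin periodinane, CH2Cl2, 0 °C to rt; used at once
Reagents that add atoms: none
Why: Dess–Martin oxidation of a benzylic, allylic alcohol should give the aryl vinyl ketone under neutral conditions that spare the silyl ether.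

**Step 8**
Reactants: 6 2-(3-methylbut-2-en-1-yl)-5-[(triisopropylsilyl)oxy]benzene-1,3-diol (1.3 equiv) and 10 1-{3-methoxy-5-[(triisopropylsilyl)oxy]phenyl}prop-2-en-1-one
Product: 14 (2S)-2-{3-methoxy-5-[(triisopropylsilyl)oxy]phenyl}-8-(3-methylbut-2-en-1-yl)-5-[(triisopropylsilyl)oxy]chroman-7-ol, via ketone adduct 11 (not isolated), via hemiketal 12 (not isolated), via chroman-2-ylium ion 13 (not isolated)
Conditions: (R)-TRIP [(R)-3,3'-bis(2,4,6-triisopropylphenyl)-1,1'-binaphthyl-2,2'-diyl hydrogen phosphate] (10 mol %), Hantzsch ester (diethyl 2,6-dimethyl-1,4-dihydropyridine-3,5-dicarboxylate, 1.3 equiv), 5 Å MS, toluene, slow addition of 10 at rt, then 45 °C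
Reagents that add atoms: none
Why: Proposed new method: the phosphoric acid should activate enone 10 and the phenol of 6 for Friedel–Crafts conjugate addition of ring carbon C4 (or its equivalent C6) of 6 to the CH2 terminus (C4–C4a, ketone 11), the one free hydroxyl ortho to the new chain then adds to the carbonyl (O1–C2, hemiketal 12), acid-induced loss of water gives the planar 2-arylchroman-2-ylium ion 13 paired with the chiral phosphate, and the Hantzsch ester, held by an N–H···O=P hydrogen bond, transfers hydride to one face of C2. The closest known reaction types are the Brønsted-acid Friedel–Crafts Michael addition of phloroglucinol-type phenols to enones, the acid/Et3SiH reductive cyclization of 3-(2-hydroxyaryl)-1-arylpropan-1-ones to racemic flavans, and the chiral phosphoric acid/Hantzsch ester transfer hydrogenation of cyclic oxocarbenium (benzopyrylium, isochromenylium) and iminium ion pairs; new are their merger into one operation and the enantioselective reduction of a chroman-2-ylium ion. Ring C closes by a 6-exo-trig hemiketalization. The C2 stereocenter is set under catalyst control by the chiral phosphate counter-anion in the hydride transfer, neither precursor carrying a stereocenter. The step needs C- over O-alkylation, closure through the oxygen next to the prenylated carbon, mono-alkylation and an untouched prenyl alkene: the twofold axis of 6 makes both ring C–H/O–H pairs identical, the TIPS ether blocks the only other ortho oxygen, reversible oxa-Michael addition funnels to the C-adduct, excess 6 and slow addition of 10 limit a second alkylation, and hydride goes only to the cation.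

**Step 9**
Reactants: 14 (2S)-2-{3-methoxy-5-[(triisopropylsilyl)oxy]phenyl}-8-(3-methylbut-2-en-1-yl)-5-[(triisopropylsilyl)oxy]chroman-7-ol
Product: 15 (2S)-2-(3-hydroxy-5-methoxyphenyl)-8-(3-methylbut-2-en-1-yl)chromane-5,7-diol
Conditions: Bu4NF (2.5 equiv), AcOH (2.5 equiv), THF, 0 °C to rt, under argon
Reagents that add atoms: none
Why: Fluoride-driven desilylation of both aryl TIPS ethers under acetic acid buffering should free the three phenols without touching the prenyl alkene or the C2 benzylic ether stereocenter.

**Compound list**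
1 | phloroglucinol (benzene-1,3,5-triol) | Oc1cc(O)cc(O)c1 | starting material
2 | 5-[(triisopropylsilyl)oxy]benzene-1,3-diol | CC(C)[Si](Oc1cc(O)cc(O)c1)(C(C)C)C(C)C | intermediate
3 | [3,5-bis(methoxymethoxy)phenoxy]triisopropylsilane | COCOc1cc(OCOC)cc(O[Si](C(C)C)(C(C)C)C(C)C)c1 | intermediate
4 | {2,6-bis(methoxymethoxy)-4-[(triisopropylsilyl)oxy]phenyl}lithium (aryllithium, not isolated) | [Li]c1c(OCOC)cc(O[Si](C(C)C)(C(C)C)C(C)C)cc1OCOC | intermediate
5 | [3,5-bis(methoxymethoxy)-4-(3-methylbut-2-en-1-yl)phenoxy]triisopropylsilane | COCOc1cc(O[Si](C(C)C)(C(C)C)C(C)C)cc(OCOC)c1CC=C(C)C | intermediate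
6 | 2-(3-methylbut-2-en-1-yl)-5-[(triisopropylsilyl)oxy]benzene-1,3-diol | CC(C)=CCc1c(O)cc(O[Si](C(C)C)(C(C)C)C(C)C)cc1O | intermediate
7 | 3-hydroxy-5-methoxybenzaldehyde | COc1cc(O)cc(C=O)c1 | starting material
8 | 3-methoxy-5-[(triisopropylsilyl)oxy]benzaldehyde | COc1cc(C=O)cc(O[Si](C(C)C)(C(C)C)C(C)C)c1 | intermediate
9 | rac-1-{3-methoxy-5-[(triisopropylsilyl)oxy]phenyl}prop-2-en-1-ol | COc1cc(C(O)C=C)cc(O[Si](C(C)C)(C(C)C)C(C)C)c1 | intermediate
10 | 1-{3-methoxy-5-[(triisopropylsilyl)oxy]phenyl}prop-2-en-1-one | COc1cc(C(=O)C=C)cc(O[Si](C(C)C)(C(C)C)C(C)C)c1 | intermediate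
11 | 3-{2,4-dihydroxy-3-(3-methylbut-2-en-1-yl)-6-[(triisopropylsilyl)oxy]phenyl}-1-{3-methoxy-5-[(triisopropylsilyl)oxy]phenyl}propan-1-one (ketone adduct, not isolated) | COc1cc(C(=O)CCc2c(O[Si](C(C)C)(C(C)C)C(C)C)cc(O)c(CC=C(C)C)c2O)cc(O[Si](C(C)C)(C(C)C)C(C)C)c1 | intermediate
12 | rac-2-{3-methoxy-5-[(triisopropylsilyl)oxy]phenyl}-8-(3-methylbut-2-en-1-yl)-5-[(triisopropylsilyl)oxy]chromane-2,7-diol (hemiketal, not isolated) | COc1cc(C2(O)CCc3c(O[Si](C(C)C)(C(C)C)C(C)C)cc(O)c(CC=C(C)C)c3O2)cc(O[Si](C(C)C)(C(C)C)C(C)C)c1 | intermediate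
13 | 7-hydroxy-2-{3-methoxy-5-[(triisopropylsilyl)oxy]phenyl}-8-(3-methylbut-2-en-1-yl)-5-[(triisopropylsilyl)oxy]chroman-2-ylium ion, paired with the chiral phosphate (not isolated) | COc1cc(C2=[O+]c3c(CC=C(C)C)c(O)cc(O[Si](C(C)C)(C(C)C)C(C)C)c3CC2)cc(O[Si](C(C)C)(C(C)C)C(C)C)c1 | intermediate
14 | (2S)-2-{3-methoxy-5-[(triisopropylsilyl)oxy]phenyl}-8-(3-methylbut-2-en-1-yl)-5-[(triisopropylsilyl)oxy]chroman-7-ol | COc1cc(O[Si](C(C)C)(C(C)C)C(C)C)cc([C@@H]2CCc3c(O[Si](C(C)C)(C(C)C)C(C)C)cc(O)c(CC=C(C)C)c3O2)c1 | intermediate
15 | (2S)-2-(3-hydroxy-5-methoxyphenyl)-8-(3-methylbut-2-en-1-yl)chromane-5,7-diol | COc1cc(O)cc([C@@H]2CCc3c(O)cc(O)c(CC=C(C)C)c3O2)c1 | target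

**Step count**
Total steps: 9. Longest linear sequence: 6 (steps 1, 2, 3, 4, 8, 9).

**Steps most likely to fail**

Step 8 (Proposed new method). What may go wrong:
- poor facial selectivity in the hydride transfer, because the oxocarbenium ion has no hydrogen-bond donor to anchor it to the phosphate;
- conjugate reduction or polymerization of the enone before the Friedel–Crafts addition;
- a second alkylation at the remaining activated ring carbon.

Fallback with known chemistry: it sets out from ketone 11, now made and isolated from 6 and 10 with an achiral acid (diphenyl phosphate 10 mol %, toluene, rt), and comes back at 14. Asymmetric transfer hydrogenation of 11 with RuCl[(R,R)-TsDPEN](p-cymene) in HCO2H/Et3N should give the (R)-carbinol 4-[(3R)-3-hydroxy-3-{3-methoxy-5-[(triisopropylsilyl)oxy]phenyl}propyl]-2-(3-methylbut-2-en-1-yl)-5-[(triisopropylsilyl)oxy]benzene-1,3-diol F1. Mitsunobu cyclization (PPh3, DIAD, THF, 0 °C, dilute) through the ortho phenol should then close ring C with inversion to 14; the meta-dioxygenated ring B disfavours ionization, so clean SN2 inversion is expected.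

Step 4. What may go wrong: acid-catalysed addition of a neighbouring phenol across the prenyl double bond during acetal cleavage, or solvolysis of the silyl ether on prolonged exposure.

Fallback: it sets out from 3 and comes back at 6. Lithiation as in step 3 (aryllithium 4) and quenching with allyl bromide should give [4-allyl-3,5-bis(methoxymethoxy)phenoxy]triisopropylsilane F2. The same HCl/MeOH cleavage, to which a terminal allyl group is indifferent, should give 2-allyl-5-[(triisopropylsilyl)oxy]benzene-1,3-diol F3. Cross-metathesis with excess 2-methylbut-2-ene (second-generation Grubbs catalyst, CH2Cl2, 40 °C) then builds the prenyl terminus after all acid steps, giving 6.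

Step 1. What may go wrong: over-silylation and difficult separation in the statistical mono-protection.

Fallback: no numbered compound precedes step 1, so it sets out from commercial 3,5-bis(benzyloxy)phenol in place of 1 and comes back at 2. Silylation (TIPSCl, imidazole, DMF) should give [3,5-bis(benzyloxy)phenoxy]triisopropylsilane F4, and hydrogenolysis (H2, Pd/C, EtOAc, rt) of both benzyl ethers gives 2 without any statistical step.

**Further compounds**
F1 | step 8 | 4-[(3R)-3-hydroxy-3-{3-methoxy-5-[(triisopropylsilyl)oxy]phenyl}propyl]-2-(3-methylbut-2-en-1-yl)-5-[(triisopropylsilyl)oxy]benzene-1,3-diol | COc1cc(O[Si](C(C)C)(C(C)C)C(C)C)cc([C@H](O)CCc2c(O[Si](C(C)C)(C(C)C)C(C)C)cc(O)c(CC=C(C)C)c2O)c1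
F2 | step 4 | [4-allyl-3,5-bis(methoxymethoxy)phenoxy]triisopropylsilane | COCOc1cc(O[Si](C(C)C)(C(C)C)C(C)C)cc(OCOC)c1CC=C
F3 | step 4 | 2-allyl-5-[(triisopropylsilyl)oxy]benzene-1,3-diol | C=CCc1c(O)cc(O[Si](C(C)C)(C(C)C)C(C)C)cc1O
F4 | step 1 | [3,5-bis(benzyloxy)phenoxy]triisopropylsilane | CC(C)[Si](Oc1cc(OCc2ccccc2)cc(OCc2ccccc2)c1)(C(C)C)C(C)C
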